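Start from the amounts: what a flask makes per minute, as a share of its E, I take to go with the loading of Q times [D], so that the earlier runs can be read as one clock.

| flask | E | D | Q | temperature | remark | time |
|---|---|---|---|---|---|---|
| elm | 11 mM | 1 equiv | 3.6 mol% | 80 °C | run made earlier |  |
| larch | 11 mM | 1 equiv | 21 mol% | 124 °C | run made earlier |  |
| birch | 11 mM | 1.8 equiv | 15 mol% | 80 °C | run made earlier |  |
| beta | 6.0 mM | 1.00 equiv | 25 mol% | 100 °C |  | 30 min |
| gamma | 30 mM | 4.00 equiv | 15 mol% | 100 °C |  | 30 min |
| theta | 11 mM | 1.00 equiv | 25 mol% | 120 °C |  | 30 min |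
| eta | 11 mM | 1.00 equiv | 15 mol% | 100 °C |  | 30 min |
| epsilon | 11 mM | 1.00 equiv | 4 mol% | 60 °C |  | 30 min |
| alpha | 11 mM | 1.00 equiv | 4 mol% | 140 °C |  | 30 min |

| run | time / min | L / % |
|---|---|---|
| elm | 6.00 | 0.7 |
| elm | 10.0 | 0 |
| elm | 15.0 | 0.6 |
| elm | 25.0 | 2.5 |
| elm | 50.0 | 4.4 |
| elm | 80.0 | 5.4 |
| larch | 0.833 | 1.1 |
| larch | 1.33 | 3.6 |
| larch | 2.00 | 5.3 |
| larch | 3.00 | 9.9 |
| larch | 6.00 | 18.7 |
| larch | 10.0 | 26.3 |
| birch | 6.00 | 1.7 |
| birch | 15.0 | 3.7 |
| birch | 20.0 | 7.7 |
| birch | 40.0 | 17.6 |
| birch | 80.0 | 34.8 |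

(each reading ± 1 percentage point)

- the earlier runs were read with a standard deviation of 1 percentage point

* all flasks from highest to lowest amount of L, in percent of the E charged, at 30 min (beta / gamma / theta / eta / epsilon / alpha)
* the same order at 2.0 h (beta / gamma / theta / eta / epsilon / alpha)
* the amount of L, in percent of the E charged of the flask you put first, at 30 min
* the amount of L, in percent of the E charged of the flask you put last, at 30 min

Birch climbs straight from 20.0 min to 80.0 min. Invert that slope and you have the time in which birch would turn over its whole charge of E at that pace. Call it the turnover time, 221 min, a turnover frequency turned upside down and scaled by the loading. Scaled to elm's Q and D it becomes 1660 min, which gives 4.82% at 80.0 min. Elm read 5.4%, and since that is another run, this is a check of the scaling.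

Larch, read from 3.00 min to 6.00 min, has a turnover time of 34.1 min. On equal amounts it runs faster than birch by a factor 8.35. 100 °C lies near the reciprocal middle of 80 °C and 124 °C, so I take the square root of that factor for the step, and the same root again down to 60 °C.

Now my ladder, fastest first. The lag comes lowest: elm shows nothing beyond scatter up to 15.0 min, while larch holds 3.6% at 1.33 min. Then gamma, at 12.6 min, is shorter than the 30 min asked. Its E can use up only a quarter of its D, so [D] holds and gamma should be nearly finished. Theta, scaled from larch by loading, reads 28.6 min, but at 1.00 equiv its [D] falls with every L made. Eta reads 138 min, about 21.7% at 30 min. Epsilon reads 4320 min, so 0.694% before any lag is counted. I put gamma first and epsilon last.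

The forecast gives theta > gamma > beta > eta > alpha > epsilon at 30 min and gamma > theta > beta > eta > alpha > epsilon at 2.0 h, with top 36% (range 27% to 50%) and low 0.4% (range 0% to 1.5%). Its ground for gamma: “Gamma, protected by excess D, runs at about 1 %/min or more”. Here my reckoning differs from it: mine puts gamma first at 30 min as well.

Gamma gives 99.9% against the forecast's 36%, the number you get by taking over birch's last reading; the order is gamma > theta > alpha > eta > beta > epsilon at 30 min and gamma > theta > alpha > eta > beta > epsilon at 2.0 h, and epsilon gives 0.194%. Over 30 min gamma's turnover time of 12.6 min counts 2.38 turnovers; at 15.0 min gamma already held 93.2% of L, with 76.7% of its own charge of D left.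

    E + Q ⇌ Q + Z (K = 2.30, k = 4.00 M⁻¹ s⁻¹, Ea = 57.0 kJ mol⁻¹, ΔH = −32.0 kJ mol⁻¹)
    Q + Z ⇌ G (K = 280 M⁻¹, k = 7.50 M⁻¹ s⁻¹, Ea = 70.0 kJ mol⁻¹, ΔH = −33.0 kJ mol⁻¹)
    D + G → Q + L (k = 0.150 M⁻¹ s⁻¹, Ea = 71.0 kJ mol⁻¹)
    (constants at 100 °C)

Take a flask like epsilon, but with 1.6 mol% of Q. The clock stretches to 10800 min, or 0.278% at 30 min with no lag counted. The computed flask holds less than that, 0.0416%.

(The numbers in the tables stem from a simulated flask with made-up constants; scatter was added.)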